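**Plan**
Cuts: the C2'–C3' single bond of the (1'E,3'E)-butadienyl linker (Stille), the C3'=C4' alkene next to the oxolane (Takai), C3–C4 and O2–C1 of the isochromenone (toluate acylation, enol lactonisation), and last O1–C5 together with C2–C3 of the oxolane ((3+2) annulation).
Enabling feature: in the oxolane ring, O1–C2 is the C=O of an aldehyde and C5–C4–C3 are the three carbons of a cyclopropane. The methyl-bearing C5 is the donor carbon. The carbinol carbon C3 is the former diester (acceptor) carbon, later cut down to a ketone.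
Fragment A, forward: (R)-propane-1,2-diol → cyclic sulfate → (S)-methylcyclopropane diester → annulation closes the oxolane → C3 diester degraded to ketone → reduction, silylation, C2 arm unmasked to the aldehyde → (E)-iodoalkene.
Fragment B, forward: methyl orsellinate is chlorinated, silylated, acylated at its methyl group with a β-stannylacrylic Weinreb amide and closed to the isochromenone ring. Fragments A and B are then coupled and desilylated.
Stereochemistry: C5 comes from the diol through two successive inversions, C2 from the 2,5-cis-selective ring closure, and C3 from hydride attack anti to both ring substituents. Alkene geometry comes from the Takai step and from (E)-bis(stannyl)ethene, and is retained in the coupling.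

Key step: step 3

Assumption: (benzyloxy)acetaldehyde, methyl 2,4-dihydroxy-6-methylbenzoate, (E)-1,2-bis(tributylstannyl)ethene and N-methoxy-N-methylcarbamoyl chloride are treated as purchasable, and C3-epimer mixtures formed between the diester and the ketone are carried on unseparated because C3 becomes trigonal.

Step 1
Reactants: 1 (2R)-propane-1,2-diol
Product: 3 (4R)-4-methyl-1,3,2-dioxathiolane 2,2-dioxide, via cyclic sulfite 2 (not isolated)
Conditions: SOCl2, CH2Cl2, reflux; then RuCl3·xH2O (cat.), NaIO4, MeCN–H2O, 0 °C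
Reagents that add atoms: thionyl chloride SOCl2, O=S(Cl)Cl; sodium periodate NaIO4, [Na+].[O-]I(=O)(=O)=O
Why: Cyclic sulfite formation followed by ruthenium-catalysed periodate oxidation (one-pot cyclic sulfate synthesis) changes only the O–H bonds, so the carbinol stereocentre of 1 is carried over unchanged.

Step 2
Reactants: 3 (4R)-4-methyl-1,3,2-dioxathiolane 2,2-dioxide; 4 dimethyl malonate
Product: 6 dimethyl (2S)-2-methylcyclopropane-1,1-dicarboxylate, via open-chain sodium alkyl sulfate 5 (not isolated)
Conditions: NaH (2.1 equiv), 1,2-dimethoxyethane, 23 °C → reflux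
Reagents that add atoms: none
Why: Double SN2 alkylation of malonate by a 1,2-cyclic sulfate: the enolate opens the ring at the primary carbon and the second enolate displaces the secondary sulfate in a 3-exo-tet closure with inversion, so the (R)-diol carbon should become (S) in 6 (the reverse order of attack inverts the same carbon once and leads to the same enantiomer).

Step 3
Reactants: 6 dimethyl (2S)-2-methylcyclopropane-1,1-dicarboxylate; 7 (benzyloxy)acetaldehyde
Product: 8 dimethyl (2R,5R)-2-[(benzyloxy)methyl]-5-methyloxolane-3,3-dicarboxylate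
Conditions: SnCl4 (20 mol %), 7 (3 equiv, slow addition), CH2Cl2, 23 °C
Reagents that add atoms: none
Why: SnCl4 chelates the two ester carbonyls of 6 and polarises the C1–C2 bond; the carbonyl oxygen of 7 attacks the methyl-bearing carbon from the rear in an SN2-like opening of the tight ion pair (O1–C5 formed), and the tin malonate enolate thus released adds to the oxocarbenium carbon (C2–C3 formed). The closest known reaction type is the Lewis-acid-catalysed (3+2) annulation of donor–acceptor cyclopropane-1,1-diesters with aldehydes, which under SnCl4 reaches from aryl and vinyl donors to simple n-alkyl donors, so a methyl donor sits at the slow end of the known scope. The oxolane closes by an aldol-type 5-(enolexo)-endo-trig attack, which is allowed here because the acceptor is a cationic C=O+ unit. C5 is controlled by inversion at the stereocentre of (S)-6 and should emerge R, while C2 is controlled by an envelope transition state with methyl and benzyloxymethyl both pseudoequatorial, which gives the 2,5-cis (2R) isomer. The step needs attack at the substituted carbon rather than at CH2, secured by the larger cationic character of the secondary carbon, and stereospecific opening rather than free ionisation, which the weakly stabilising methyl group favours. Slow addition of excess 7 is meant to keep the tin on the diester and not in a five-membered chelate with the α-benzyloxy aldehyde.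

Step 4
Reactants: 8 dimethyl (2R,5R)-2-[(benzyloxy)methyl]-5-methyloxolane-3,3-dicarboxylate
Product: 9 methyl (2R,5R)-2-[(benzyloxy)methyl]-5-methyloxolane-3-carboxylate (C3 epimers)
Conditions: LiCl (3 equiv), H2O (2 equiv), DMSO, 150 °C
Reagents that add atoms: none
Why: Krapcho dealkoxycarbonylation: chloride demethylates one ester, the carboxylate loses CO2 and the enolate is protonated, while C2 and C5 bear no acidic hydrogen and the new C3 centre may stay a mixture because it is erased in step 6.

Step 5
Reactants: 9 methyl (2R,5R)-2-[(benzyloxy)methyl]-5-methyloxolane-3-carboxylate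
Product: 10 methyl (2S,5R)-2-[(benzyloxy)methyl]-3-hydroxy-5-methyloxolane-3-carboxylate (C3 configuration inconsequential)
Conditions: KN(SiMe3)2, THF, −78 °C; 3-phenyl-2-(phenylsulfonyl)oxaziridine, −78 °C; AcOH quench
Reagents that add atoms: 3-phenyl-2-(phenylsulfonyl)-1,2-oxaziridine, O=S(=O)(c1ccccc1)N1OC1c1ccccc1
Why: Enolate hydroxylation with an N-sulfonyloxaziridine (Davis oxidation): the exocyclic potassium enolate of 9 is oxygenated at C3, and β-elimination of O1 should be slow at −78 °C because the endocyclic C2–O1 bond lies close to the nodal plane of the enolate.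

Step 6
Reactants: 10 methyl (2S,5R)-2-[(benzyloxy)methyl]-3-hydroxy-5-methyloxolane-3-carboxylate
Product: 12 (2S,5R)-2-[(benzyloxy)methyl]-5-methyloxolan-3-one, via crude 1,2-diol 11 (not isolated)
Conditions: LiAlH4, THF, 0 °C, aqueous work-up; then NaIO4, THF–pH 7 buffer, 0 °C
Reagents that add atoms: none
Why: Ester reduction followed by periodate glycol cleavage (Malaprade reaction) removes the exocyclic carbon as formaldehyde at neutral pH, where the β-benzyloxy ketone should neither epimerise at C2 nor eliminate benzyl alcohol.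

Step 7
Reactants: 12 (2S,5R)-2-[(benzyloxy)methyl]-5-methyloxolan-3-one
Product: 13 (2S,3S,5R)-2-[(benzyloxy)methyl]-5-methyloxolan-3-ol
Conditions: LiBH(s-Bu)3, THF, −78 °C; then aq NaOH, H2O2, 0 °C
Reagents that add atoms: none
Why: Bulky trialkylborohydride reduction: hydride reaches the C3 carbonyl from the ring face opposite the cis C2 and C5 substituents, which places the new hydroxyl syn to both and sets (3S), and the low temperature outruns enolisation.

Step 8
Reactants: 13 (2S,3S,5R)-2-[(benzyloxy)methyl]-5-methyloxolan-3-ol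
Product: 14 {[(2S,3S,5R)-2-[(benzyloxy)methyl]-5-methyloxolan-3-yl]oxy}(tert-butyl)dimethylsilane
Conditions: TBSOTf, 2,6-lutidine, CH2Cl2, 0 °C
Reagents that add atoms: tert-butyldimethylsilyl trifluoromethanesulfonate (TBSOTf), CC(C)(C)[Si](C)(C)OS(=O)(=O)C(F)(F)F
Why: Silyl triflate silylation of a hindered secondary alcohol under weakly basic conditions breaks only the O–H bond, so C3 keeps its configuration.

Step 9
Reactants: 14 {[(2S,3S,5R)-2-[(benzyloxy)methyl]-5-methyloxolan-3-yl]oxy}(tert-butyl)dimethylsilane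
Product: 15 [(2S,3S,5R)-3-{[tert-butyl(dimethyl)silyl]oxy}-5-methyloxolan-2-yl]methanol
Conditions: H2 (1 atm), Pd/C (10 wt %), EtOAc, 23 °C
Reagents that add atoms: none
Why: Catalytic hydrogenolysis cleaves the benzylic C–O bond only, and in ethyl acetate the TBS ether and the ring C–O bonds should stay intact.

Step 10
Reactants: 15 [(2S,3S,5R)-3-{[tert-butyl(dimethyl)silyl]oxy}-5-methyloxolan-2-yl]methanol
Product: 16 (2R,3S,5R)-3-{[tert-butyl(dimethyl)silyl]oxy}-5-methyloxolane-2-carbaldehyde
Conditions: 2,2,6,6-tetramethylpiperidin-1-oxyl (TEMPO, 10 mol %), PhI(OAc)2, CH2Cl2, 23 °C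
Reagents that add atoms: none
Why: Nitroxyl-catalysed alcohol oxidation stops at the aldehyde and runs without base, so the α-alkoxy centre C2 should not epimerise and silanol should not be eliminated (the change of the C2 descriptor to R is a priority effect only).

Step 11
Reactants: 16 (2R,3S,5R)-3-{[tert-butyl(dimethyl)silyl]oxy}-5-methyloxolane-2-carbaldehyde
Product: 17 tert-butyl({(2S,3S,5R)-2-[(E)-2-iodoethenyl]-5-methyloxolan-3-yl}oxy)dimethylsilane
Conditions: CrCl2 (6 equiv), CHI3 (2 equiv), THF–1,4-dioxane, 0 → 23 °C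
Reagents that add atoms: iodoform CHI3, IC(I)I
Why: Takai olefination: the geminal dichromium species formed from CHI3 and divalent chromium adds to the aldehyde and eliminates to the (E)-iodoalkene under non-basic conditions that spare C2.

Step 12
Reactants: 18 methyl 2,4-dihydroxy-6-methylbenzoate
Product: 19 methyl 3-chloro-4,6-dihydroxy-2-methylbenzoate
Conditions: SO2Cl2 (1.05 equiv), Et2O–CH2Cl2, 0 °C
Reagents that add atoms: sulfuryl chloride SO2Cl2, O=S(=O)(Cl)Cl
Why: Electrophilic aromatic chlorination: in orsellinate-type resorcylates the ring position between the methyl group and the non-chelated hydroxyl (para to the ester-chelated hydroxyl) is the one known to react first, and one equivalent at 0 °C should hold back dichlorination.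

Step 13
Reactants: 19 methyl 3-chloro-4,6-dihydroxy-2-methylbenzoate
Product: 20 methyl 3-chloro-2-methyl-4,6-bis{[tri(propan-2-yl)silyl]oxy}benzoate
Conditions: TIPSOTf (2.4 equiv), 2,6-lutidine, CH2Cl2, 0 → 23 °C
Reagents that add atoms: triisopropylsilyl trifluoromethanesulfonate (TIPSOTf), CC(C)[Si](C(C)C)(C(C)C)OS(=O)(=O)C(F)(F)F
Why: Phenol silylation with a silyl triflate also reaches the ester-chelated hydroxyl, and TIPS is chosen because aryl TIPS ethers resist amide bases, amidine bases and methanol yet fall to fluoride.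

Step 14
Reactants: 21 (E)-1,2-bis(tributylstannyl)ethene; 22 N-methoxy-N-methylcarbamoyl chloride
Product: 24 (2E)-N-methoxy-N-methyl-3-(tributylstannyl)prop-2-enamide, via stannylvinyllithium 23 (not isolated)
Conditions: n-BuLi (1.0 equiv), THF, −78 °C; then 22, −78 → 0 °C
Reagents that add atoms: none
Why: Tin–lithium exchange at one terminus of 21 retains the E geometry, and nucleophilic acyl substitution of the vinyllithium on the carbamoyl chloride gives a Weinreb amide far less electrophilic than 22, so a second addition should be minor.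

Step 15
Reactants: 20 methyl 3-chloro-2-methyl-4,6-bis{[tri(propan-2-yl)silyl]oxy}benzoate; 24 (2E)-N-methoxy-N-methyl-3-(tributylstannyl)prop-2-enamide
Product: 25 methyl 3-chloro-2-[(3E)-2-oxo-4-(tributylstannyl)but-3-en-1-yl]-4,6-bis{[tri(propan-2-yl)silyl]oxy}benzoate
Conditions: LiN(i-Pr)2, THF, −78 °C; then 24, −78 °C, short contact time; AcOH quench
Reagents that add atoms: none
Why: Lateral lithiation of an ortho-toluate and acylation with a Weinreb amide: the ester-stabilised benzylic anion should add 1,2 because the amide is a poor Michael acceptor whose β-carbon is shielded by Bu3Sn, and the chelated tetrahedral adduct prevents over-addition.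

Step 16
Reactants: 25 methyl 3-chloro-2-[(3E)-2-oxo-4-(tributylstannyl)but-3-en-1-yl]-4,6-bis{[tri(propan-2-yl)silyl]oxy}benzoate
Product: 26 5-chloro-3-[(E)-2-(tributylstannyl)ethenyl]-6,8-bis{[tri(propan-2-yl)silyl]oxy}-1H-isochromen-1-one
Conditions: 1,8-diazabicyclo[5.4.0]undec-7-ene (DBU, 0.3 equiv), 4 Å molecular sieves, toluene, 23 → 60 °C
Reagents that add atoms: none
Why: Base-catalysed enol lactonisation (6-exo-trig acyl substitution): the doubly activated benzylic CH2 enolises towards the arene, the enol oxygen attacks the neighbouring ester and methanol is lost to the sieves, all without acid, which spares the vinylstannane and the silyl ethers.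

Step 17
Reactants: 17 tert-butyl({(2S,3S,5R)-2-[(E)-2-iodoethenyl]-5-methyloxolan-3-yl}oxy)dimethylsilane; 26 5-chloro-3-[(E)-2-(tributylstannyl)ethenyl]-6,8-bis{[tri(propan-2-yl)silyl]oxy}-1H-isochromen-1-one
Product: 27 3-{(1E,3E)-4-[(2S,3S,5R)-3-{[tert-butyl(dimethyl)silyl]oxy}-5-methyloxolan-2-yl]buta-1,3-dien-1-yl}-5-chloro-6,8-bis{[tri(propan-2-yl)silyl]oxy}-1H-isochromen-1-one
Conditions: Pd2(dba)3 (5 mol %), AsPh3 (20 mol %), N-methylpyrrolidone, 23 °C, dark
Reagents that add atoms: none
Why: Stille coupling: insertion of zerovalent palladium into the vinyl C–I bond, transmetalation from tin and reductive elimination all retain alkene geometry and should give the (E,E)-diene, while the hindered aryl chloride is inert at room temperature.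

Step 18
Reactants: 27 3-{(1E,3E)-4-[(2S,3S,5R)-3-{[tert-butyl(dimethyl)silyl]oxy}-5-methyloxolan-2-yl]buta-1,3-dien-1-yl}-5-chloro-6,8-bis{[tri(propan-2-yl)silyl]oxy}-1H-isochromen-1-one
Product: 28 5-chloro-6,8-dihydroxy-3-{(1E,3E)-4-[(2S,3S,5R)-3-hydroxy-5-methyloxolan-2-yl]buta-1,3-dien-1-yl}-1H-isochromen-1-one
Conditions: Bu4NF (4 equiv), AcOH (4 equiv), THF, 0 → 23 °C
Reagents that add atoms: none
Why: Fluoride-induced desilylation: buffered Bu4NF should cleave the two aryl TIPS ethers at once and the secondary TBS ether more slowly, and the near-neutral medium protects the dienylic C2–O1 bond from ionisation and the lactone from opening, with no stereocentre touched.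

**Compound list**
1 | (2R)-propane-1,2-diol | C[C@@H](O)CO | starting material
2 | (4R)-4-methyl-1,3,2-dioxathiolane 2-oxide (epimers at sulfur) | C[C@@H]1COS(=O)O1 | intermediate
3 | (4R)-4-methyl-1,3,2-dioxathiolane 2,2-dioxide | C[C@@H]1COS(=O)(=O)O1 | intermediate
4 | dimethyl malonate | COC(=O)CC(=O)OC | starting material
5 | sodium (2R)-5-methoxy-4-(methoxycarbonyl)-5-oxopentan-2-yl sulfate | C[C@@H](OS(=O)(=O)[O-])CC(C(=O)OC)C(=O)OC.[Na+] | intermediate
6 | dimethyl (2S)-2-methylcyclopropane-1,1-dicarboxylate | C[C@H]1CC1(C(=O)OC)C(=O)OC | intermediate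
7 | (benzyloxy)acetaldehyde | O=CCOCc1ccccc1 | starting material
8 | dimethyl (2R,5R)-2-[(benzyloxy)methyl]-5-methyloxolane-3,3-dicarboxylate | C[C@@H]1CC(C(=O)OC)(C(=O)OC)[C@H](COCc2ccccc2)O1 | intermediate
9 | methyl (2R,5R)-2-[(benzyloxy)methyl]-5-methyloxolane-3-carboxylate (C3 epimers) | C[C@@H]1CC(C(=O)OC)[C@H](COCc2ccccc2)O1 | intermediate
10 | methyl (2S,5R)-2-[(benzyloxy)methyl]-3-hydroxy-5-methyloxolane-3-carboxylate (C3 undefined) | C[C@@H]1CC(O)(C(=O)OC)[C@H](COCc2ccccc2)O1 | intermediate
11 | (2S,5R)-2-[(benzyloxy)methyl]-3-(hydroxymethyl)-5-methyloxolan-3-ol (C3 undefined) | C[C@@H]1CC(O)(CO)[C@H](COCc2ccccc2)O1 | intermediate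
12 | (2S,5R)-2-[(benzyloxy)methyl]-5-methyloxolan-3-one | C[C@@H]1CC(=O)[C@H](COCc2ccccc2)O1 | intermediate
13 | (2S,3S,5R)-2-[(benzyloxy)methyl]-5-methyloxolan-3-ol | C[C@@H]1C[C@H](O)[C@H](COCc2ccccc2)O1 | intermediate
14 | {[(2S,3S,5R)-2-[(benzyloxy)methyl]-5-methyloxolan-3-yl]oxy}(tert-butyl)dimethylsilane | C[C@@H]1C[C@H](O[Si](C)(C)C(C)(C)C)[C@H](COCc2ccccc2)O1 | intermediate
15 | [(2S,3S,5R)-3-{[tert-butyl(dimethyl)silyl]oxy}-5-methyloxolan-2-yl]methanol | C[C@@H]1C[C@H](O[Si](C)(C)C(C)(C)C)[C@H](CO)O1 | intermediate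
16 | (2R,3S,5R)-3-{[tert-butyl(dimethyl)silyl]oxy}-5-methyloxolane-2-carbaldehyde | C[C@@H]1C[C@H](O[Si](C)(C)C(C)(C)C)[C@H](C=O)O1 | intermediate
17 | tert-butyl({(2S,3S,5R)-2-[(E)-2-iodoethenyl]-5-methyloxolan-3-yl}oxy)dimethylsilane | C[C@@H]1C[C@H](O[Si](C)(C)C(C)(C)C)[C@H](/C=C/I)O1 | intermediate
18 | methyl 2,4-dihydroxy-6-methylbenzoate | COC(=O)c1c(C)cc(O)cc1O | starting material
19 | methyl 3-chloro-4,6-dihydroxy-2-methylbenzoate | COC(=O)c1c(C)c(Cl)c(O)cc1O | intermediate
20 | methyl 3-chloro-2-methyl-4,6-bis{[tri(propan-2-yl)silyl]oxy}benzoate | COC(=O)c1c(C)c(Cl)c(O[Si](C(C)C)(C(C)C)C(C)C)cc1O[Si](C(C)C)(C(C)C)C(C)C | intermediate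
21 | (E)-1,2-bis(tributylstannyl)ethene | CCCC[Sn](CCCC)(CCCC)/C=C/[Sn](CCCC)(CCCC)CCCC | starting material
22 | N-methoxy-N-methylcarbamoyl chloride | CON(C)C(=O)Cl | starting material
23 | (E)-2-(tributylstannyl)ethenyllithium | [Li]/C=C/[Sn](CCCC)(CCCC)CCCC | intermediate
24 | (2E)-N-methoxy-N-methyl-3-(tributylstannyl)prop-2-enamide | CCCC[Sn](CCCC)(CCCC)/C=C/C(=O)N(C)OC | intermediate
25 | methyl 3-chloro-2-[(3E)-2-oxo-4-(tributylstannyl)but-3-en-1-yl]-4,6-bis{[tri(propan-2-yl)silyl]oxy}benzoate | COC(=O)c1c(CC(=O)/C=C/[Sn](CCCC)(CCCC)CCCC)c(Cl)c(O[Si](C(C)C)(C(C)C)C(C)C)cc1O[Si](C(C)C)(C(C)C)C(C)C | intermediate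
26 | 5-chloro-3-[(E)-2-(tributylstannyl)ethenyl]-6,8-bis{[tri(propan-2-yl)silyl]oxy}-1H-isochromen-1-one | CCCC[Sn](CCCC)(CCCC)/C=C/c1cc2c(Cl)c(O[Si](C(C)C)(C(C)C)C(C)C)cc(O[Si](C(C)C)(C(C)C)C(C)C)c2c(=O)o1 | intermediate
27 | 3-{(1E,3E)-4-[(2S,3S,5R)-3-{[tert-butyl(dimethyl)silyl]oxy}-5-methyloxolan-2-yl]buta-1,3-dien-1-yl}-5-chloro-6,8-bis{[tri(propan-2-yl)silyl]oxy}-1H-isochromen-1-one | C[C@@H]1C[C@H](O[Si](C)(C)C(C)(C)C)[C@H](/C=C/C=C/c2cc3c(Cl)c(O[Si](C(C)C)(C(C)C)C(C)C)cc(O[Si](C(C)C)(C(C)C)C(C)C)c3c(=O)o2)O1 | intermediate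
28 | 5-chloro-6,8-dihydroxy-3-{(1E,3E)-4-[(2S,3S,5R)-3-hydroxy-5-methyloxolan-2-yl]buta-1,3-dien-1-yl}-1H-isochromen-1-one | C[C@@H]1C[C@H](O)[C@H](/C=C/C=C/c2cc3c(Cl)c(O)cc(O)c3c(=O)o2)O1 | target

Total step count: 18. Longest linear sequence: 13 (steps 1–11, 17 and 18).

**Steps most likely to fail**

Step 3. The α-benzyloxy aldehyde may tie up SnCl4 as a chelate. It may also be too weak an oxygen nucleophile for the poorly activated methyl-substituted cyclopropane, so that conversion stalls and chloride opening of the ring or aldehyde oligomerisation takes over. The fallback sets out from 6 and returns at 8.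
- The same tin-catalysed annulation is run with (E)-cinnamaldehyde, a conjugated, non-chelating and more nucleophilic aldehyde. It should give dimethyl (2S,5R)-5-methyl-2-[(E)-2-phenylethenyl]oxolane-3,3-dicarboxylate F1.
- Ozonolysis (O3, CH2Cl2, −78 °C, then Me2S) cuts the styryl group down to dimethyl (2R,5R)-2-formyl-5-methyloxolane-3,3-dicarboxylate F2.
- Reductive etherification (BnOSiMe3, Et3SiH, catalytic Me3SiOTf, CH2Cl2, −78 → 0 °C) installs the benzyl ether without ever freeing a primary alcohol that could lactonise onto the cis ester, and so delivers 8.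

Step 15. The benzylic anion may add in conjugate fashion to the acrylamide and then close onto its own ester (naphthol-type annulation), or proton transfer and loss of tin may compete with acylation. The fallback sets out from 20 and returns at 26.
- The lateral anion of 20 (LiN(i-Pr)2, THF, −78 °C) is acylated with methyl dimethoxyacetate, an acyl donor with neither a conjugate-addition site nor tin. This gives methyl 3-chloro-2-(3,3-dimethoxy-2-oxopropyl)-4,6-bis{[tri(propan-2-yl)silyl]oxy}benzoate F3.
- DBU-catalysed lactonisation as in step 16 gives 5-chloro-3-(dimethoxymethyl)-6,8-bis{[tri(propan-2-yl)silyl]oxy}-1H-isochromen-1-one F4.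
- Aqueous CF3CO2H in CH2Cl2 frees 5-chloro-1-oxo-6,8-bis{[tri(propan-2-yl)silyl]oxy}-1H-isochromene-3-carbaldehyde F5.
- An (E)-selective chromium-mediated stannyl olefination (Bu3SnCHBr2, CrCl2, LiI, THF–DMF) turns the aldehyde into 26.

Step 5. At the enolate stage, ring opening by β-elimination of O1 or capture of the enolate by the sulfonimine released from the oxidant may erode the hydroxylation. The fallback sets out from 8 and returns at 12, bypassing steps 4–6 and all C3 carbanions.
- Exhaustive saponification (KOH, aq MeOH, reflux, then cold HCl) gives (2R,5R)-2-[(benzyloxy)methyl]-5-methyloxolane-3,3-dicarboxylic acid F6.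
- Anodic oxidative bis-decarboxylation of this disubstituted malonic acid (graphite electrodes, undivided cell, NH3, MeOH, constant current, 23 °C) gives (2S,5R)-2-[(benzyloxy)methyl]-3,3-dimethoxy-5-methyloxolane F7.
- Brief treatment with 1 M HCl in THF unmasks 12.

**Further compounds**
F1 | step 3 | dimethyl (2S,5R)-5-methyl-2-[(E)-2-phenylethenyl]oxolane-3,3-dicarboxylate | C[C@@H]1CC(C(=O)OC)(C(=O)OC)[C@H](/C=C/c2ccccc2)O1
F2 | step 3 | dimethyl (2R,5R)-2-formyl-5-methyloxolane-3,3-dicarboxylate | C[C@@H]1CC(C(=O)OC)(C(=O)OC)[C@H](C=O)O1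
F3 | step 15 | methyl 3-chloro-2-(3,3-dimethoxy-2-oxopropyl)-4,6-bis{[tri(propan-2-yl)silyl]oxy}benzoate | COC(=O)c1c(CC(=O)C(OC)OC)c(Cl)c(O[Si](C(C)C)(C(C)C)C(C)C)cc1O[Si](C(C)C)(C(C)C)C(C)C
F4 | step 15 | 5-chloro-3-(dimethoxymethyl)-6,8-bis{[tri(propan-2-yl)silyl]oxy}-1H-isochromen-1-one | COC(OC)c1cc2c(Cl)c(O[Si](C(C)C)(C(C)C)C(C)C)cc(O[Si](C(C)C)(C(C)C)C(C)C)c2c(=O)o1
F5 | step 15 | 5-chloro-1-oxo-6,8-bis{[tri(propan-2-yl)silyl]oxy}-1H-isochromene-3-carbaldehyde | O=Cc1cc2c(Cl)c(O[Si](C(C)C)(C(C)C)C(C)C)cc(O[Si](C(C)C)(C(C)C)C(C)C)c2c(=O)o1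
F6 | step 5 | (2R,5R)-2-[(benzyloxy)methyl]-5-methyloxolane-3,3-dicarboxylic acid | C[C@@H]1CC(C(=O)O)(C(=O)O)[C@H](COCc2ccccc2)O1
F7 | step 5 | (2S,5R)-2-[(benzyloxy)methyl]-3,3-dimethoxy-5-methyloxolane | C[C@@H]1CC(OC)(OC)[C@H](COCc2ccccc2)O1
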